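**Retrosynthetic overview**
1. Both dihydropyran rings are opened at once. In each half the C2–C3 and C4–C4a bonds are cut and C3–C4 leaves as a two-carbon unit. Phenyl vinyl sulfone serves as the CH2CH2 equivalent, and its sulfonyl groups come off reductively in the last step. What remains is an acyclic bis(2-aryloxy-2-methylpropanoic acid), activated as its bis(N-hydroxyphthalimide) ester.
2. Enabling feature: in each chroman, O1 carries the quaternary gem-dimethyl carbon C2, which becomes a tertiary α-aryloxy radical once a carboxyl group on C2 is lost. C3–C4 is an unsubstituted ethano bridge. C4a, ortho to O1, is the only position of the otherwise fully substituted phloroglucinol ring that is a free CH in the precursor.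
3. The diarylmethine is cut at its bond to the arene of the 2-methylbutanoyl half (half A). That phenol adds enantioselectively, under catalysis, to the ortho-quinone methide of the isobutyryl half (half B, primed atoms), which is stored as a sulfone made with 6-methylheptanal.
4. Each half comes from phloroglucinol by Friedel–Crafts acylation, double MOM protection and O-alkylation of the one remaining, chelated OH with benzyl 2-bromo-2-methylpropanoate. (R)-2-Methylbutanoic acid brings in the second stereocentre.
5. Ring order: the two arenes are bought as phloroglucinol, and the two pyran rings are formed last and together, in the key step.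

Key step: step 13

Of the two pseudoenantiomeric squaramides (quinidine- and quinine-derived), the one that delivers the (R) methine is used in step 10.

**Step 1**
Reactants: 1 phloroglucinol; 2 2-methylpropanoyl chloride
Product: 3 2-methyl-1-(2,4,6-trihydroxyphenyl)propan-1-one
Conditions: AlCl3 (3.5 equiv), CH2Cl2/PhNO2, 0 to 40 °C; 1 M HCl work-up
Reagents that add atoms: none
Why: Friedel–Crafts acylation of the threefold activated arene should stop at the monoketone, because the aluminium-chelated acylphloroglucinol formed first is strongly deactivated towards a second acylation.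

**Step 2**
Reactants: 3 2-methyl-1-(2,4,6-trihydroxyphenyl)propan-1-one
Product: 4 1-[2-hydroxy-4,6-bis(methoxymethoxy)phenyl]-2-methylpropan-1-one
Conditions: MOMCl (2.1 equiv), iPr2NEt (2.5 equiv), CH2Cl2, 0 °C
Reagents that add atoms: chloromethyl methyl ether, COCCl
Why: Williamson-type etherification under amine base should take the para OH and one ortho OH, whereas the last OH is locked in a strong hydrogen bond to the ketone and stays free, which singles out the oxygen that becomes O1'.

**Step 3**
Reactants: 4 1-[2-hydroxy-4,6-bis(methoxymethoxy)phenyl]-2-methylpropan-1-one; 5 benzyl 2-bromo-2-methylpropanoate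
Product: 6 benzyl 2-[3,5-bis(methoxymethoxy)-2-(2-methylpropanoyl)phenoxy]-2-methylpropanoate
Conditions: 5 (2 equiv), Cs2CO3 (2 equiv), DMF, 50 °C
Reagents that add atoms: none
Why: Williamson etherification of the caesium phenoxide with a carbonyl-activated tertiary α-bromo ester (the classical fibrate ether synthesis) should install the O1'–C2' bond together with the gem-dimethyl group and the carboxyl handle, an excess of 5 making up for its loss by elimination.

**Step 4**
Reactants: 6 benzyl 2-[3,5-bis(methoxymethoxy)-2-(2-methylpropanoyl)phenoxy]-2-methylpropanoate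
Product: 7 benzyl 2-[3,5-dihydroxy-2-(2-methylpropanoyl)phenoxy]-2-methylpropanoate
Conditions: conc. HCl (cat.), MeOH, 40 °C
Reagents that add atoms: none
Why: Acid-catalysed transacetalisation with methanol should release both phenols and bind the formaldehyde unit as dimethoxymethane, so that it cannot bridge the nucleophilic rings, while the hindered benzyl ester and the tertiary aryl ether, whose ionisation is disfavoured by the neighbouring ester carbonyl, persist.

**Step 5**
Reactants: 7 benzyl 2-[3,5-dihydroxy-2-(2-methylpropanoyl)phenoxy]-2-methylpropanoate; 8 6-methylheptanal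
Product: 9 benzyl 2-{3,5-dihydroxy-4-[6-methyl-1-(4-methylphenyl)sulfonylheptyl]-2-(2-methylpropanoyl)phenoxy}-2-methylpropanoate (racemic at the sulfonyl-bearing carbon)
Conditions: 8 (1.05 equiv), p-TolSO2H (2 equiv), TsOH·H2O (5 mol %), EtOAc, 20 °C
Reagents that add atoms: 4-methylbenzenesulfinic acid, Cc1ccc(S(=O)O)cc1
Why: Three-component sulfonylalkylation (Friedel–Crafts hydroxyalkylation, loss of water to the ortho-quinone methide and its capture by the soft sulfinate) should occur at the CH between the two free OH groups, which is less shielded than the CH next to the bulky tertiary ether, and it stores the quinone methide in a handleable form; the new centre is racemic and is erased in step 10.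

**Step 6**
Reactants: 10 (2R)-2-methylbutanoic acid; 1 phloroglucinol
Product: 12 (2R)-2-methyl-1-(2,4,6-trihydroxyphenyl)butan-1-one, via (2R)-2-methylbutanoyl chloride 11 (not isolated)
Conditions: (COCl)2 (1.0 equiv), DMF (cat.), CH2Cl2, 0 to 20 °C; then added to 1, AlCl3 (3.5 equiv), CH2Cl2/PhNO2, 0 to 25 °C; 1 M HCl work-up
Reagents that add atoms: none
Why: Base-free acid chloride formation followed by Friedel–Crafts acylation at or below room temperature avoids ketene formation and keeps enolisation slow, so the (R) centre of the chiral-pool acid should be carried over unchanged.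

**Step 7**
Reactants: 12 (2R)-2-methyl-1-(2,4,6-trihydroxyphenyl)butan-1-one
Product: 13 (2R)-1-[2-hydroxy-4,6-bis(methoxymethoxy)phenyl]-2-methylbutan-1-one
Conditions: MOMCl (2.1 equiv), iPr2NEt (2.5 equiv), CH2Cl2, 0 °C
Reagents that add atoms: chloromethyl methyl ether, COCCl
Why: The same chelation-controlled double Williamson-type MOM etherification as in step 2 should leave only the future O1 free, and the amine base at 0 °C does not touch the α-stereocentre.

**Step 8**
Reactants: 13 (2R)-1-[2-hydroxy-4,6-bis(methoxymethoxy)phenyl]-2-methylbutan-1-one; 5 benzyl 2-bromo-2-methylpropanoate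
Product: 14 benzyl 2-{3,5-bis(methoxymethoxy)-2-[(2R)-2-methylbutanoyl]phenoxy}-2-methylpropanoate
Conditions: 5 (2 equiv), Cs2CO3 (2 equiv), DMF, 50 °C
Reagents that add atoms: none
Why: Williamson etherification as in step 3 should form O1–C2, and carbonate is far too weak a base to enolise the hindered, out-of-plane aryl sec-alkyl ketone, so the (R) centre should persist.

**Step 9**
Reactants: 14 benzyl 2-{3,5-bis(methoxymethoxy)-2-[(2R)-2-methylbutanoyl]phenoxy}-2-methylpropanoate
Product: 15 benzyl 2-{3,5-dihydroxy-2-[(2R)-2-methylbutanoyl]phenoxy}-2-methylpropanoate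
Conditions: conc. HCl (cat.), MeOH, 40 °C
Reagents that add atoms: none
Why: Acid-catalysed transacetalisation as in step 4 should free both phenols, the catalytic acid and low temperature being too mild to enolise the ketone towards its stereocentre.

**Step 10**
Reactants: 9 sulfone of half B; 15 benzyl 2-{3,5-dihydroxy-2-[(2R)-2-methylbutanoyl]phenoxy}-2-methylpropanoate
Product: 17 (R)-methine-bridged dimer dibenzyl ester [1,1-diaryl-6-methylheptane; aryl A = 4-(1-benzyloxy-2-methyl-1-oxopropan-2-yl)oxy-2,6-dihydroxy-3-[(2R)-2-methylbutanoyl]phenyl; aryl B = the same ring bearing 3-(2-methylpropanoyl) instead], via ortho-quinone methide 16 (not isolated)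
Conditions: 15 (1.2 equiv), N-[3,5-bis(trifluoromethyl)phenyl]squaramide of 9-amino-9-deoxy-epi-quinidine or 9-amino-9-deoxy-epi-quinine (10 mol %, the one that leads to the (R) methine), satd aq NaHCO3, CHCl3, 0 °C
Reagents that add atoms: none
Why: This is an organocatalytic asymmetric conjugate (Friedel–Crafts-type Michael) addition to an ortho-quinone methide released in situ from a 2-(1-sulfonylalkyl)phenol, in which the quinuclidine nitrogen expels sulfinate from 9 and then holds 15 through an acidic OH, the squaramide NH groups bind the quinone methide carbonyl, and C–C bond formation on one face of the exocyclic CH inside this hydrogen-bonded assembly sets the methine as (R), 15 reacting at its CH between the two free OH groups.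

**Step 11**
Reactants: 17 (R)-dimer dibenzyl ester
Product: 18 (R)-dimer diacid (both CO2Bn groups of 17 turned into CO2H)
Conditions: H2 (1 atm), Pd/C (10 wt %), EtOAc, 20 °C
Reagents that add atoms: none
Why: Heterogeneous hydrogenolysis of the benzyl esters is neutral, which matters because the diarylmethine flanked by four phenols tolerates neither saponification nor strong acid, and the chelated aryl ketones and the arenes are not reduced at this pressure.

**Step 12**
Reactants: 18 (R)-dimer diacid
Product: 19 (R)-dimer bis(1,3-dioxoisoindolin-2-yl) ester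
Conditions: N-hydroxyphthalimide (2.2 equiv), DIC (2.2 equiv), DMAP (10 mol %), CH2Cl2, 0 to 20 °C
Reagents that add atoms: N-hydroxyphthalimide, O=C1c2ccccc2C(=O)N1O
Why: In this Steglich-type carbodiimide esterification the acidic, unhindered N–OH nucleophile should outcompete the four hindered, hydrogen-bonded phenols for the O-acylisourea.

**Step 13**
Reactants: 19 (R)-dimer bis(1,3-dioxoisoindolin-2-yl) ester; 20 phenyl vinyl sulfone
Product: 21 (R)-dimer bis[4-(phenylsulfonyl)chroman] (target skeleton with PhSO2 at C4 and at C4'; mixture of isomers at these two carbons)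
Conditions: 20 (6 equiv), fac-Ir(ppy)3 (2 mol %), AcOH (4 equiv), degassed DMA (0.05 M), 450 nm LEDs, 20 °C
Reagents that add atoms: none
Why: Excited fac-Ir(ppy)3 transfers one electron to each N-acyloxyphthalimide, which loses phthalimide anion and CO2 to give the tertiary, nucleophilic α-aryloxy radical at C2; this adds Giese-fashion to the CH2 terminus of the electron-poor olefin (C2–C3 bond), the electrophilic α-sulfonyl radical at C4 then attacks the electron-rich arene at C4a (C4–C4a bond), and tetravalent iridium oxidises the cyclohexadienyl radical before proton loss restores the arene, so the cycle is redox-neutral. The closest known reaction type is the photoredox decarboxylative (4+2) radical annulation of aryloxyalkyl N-hydroxyphthalimide esters with electron-poor olefins to chromans, run here on both halves in the same flask, so that four C–C bonds and both pyran rings arise in one operation. Each pyran ring closes by ortho attack of the C4 radical on the arene (six-membered ring, formally 6-endo with respect to the C8a–C4a bond, helped by the gem-dimethyl effect) in preference to the strained 5-exo ipso attack at C8a. The new stereocentres at C4 and C4' are not controlled and need not be, because both are erased in step 14, while the methine and the acyl α-carbon are not involved under these neutral, buffered conditions. Regioselectivity is secured because C4a is the only unsubstituted ring carbon and the other ortho position, C8, carries the acyl group. Chemoselectivity is secured by the alternating polarity (nucleophilic radical with electron-poor olefin, electrophilic radical with electron-rich arene), by the excess of olefin, by the hydrogen-bond-accepting solvent that slows hydrogen transfer from the phenols, and by the low oxidising power of tetravalent iridium, which leaves the protonated phenols alone.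

**Step 14**
Reactants: 21 (R)-dimer bis[4-(phenylsulfonyl)chroman]
Product: 23 (2R)-1-{6-[(1R)-1-[5,7-dihydroxy-2,2-dimethyl-8-(2-methylpropanoyl)-3,4-dihydro-2H-chromen-6-yl]-6-methylheptyl]-5,7-dihydroxy-2,2-dimethyl-3,4-dihydro-2H-chromen-8-yl}-2-methylbutan-1-one, via bis(ortho-quinone methide) 22 (not isolated)
Conditions: NaBH4 (4 equiv), THF/EtOH 4:1, −20 to 0 °C; aq NaH2PO4 quench
Reagents that add atoms: none
Why: Phenoxide formation at O5 should expel benzenesulfinate from the doubly activated benzylic C4 (base-triggered 1,4-elimination of a 2-(sulfonylalkyl)phenol) and the ortho-quinone methide should take up hydride at C4 (conjugate borohydride reduction) much faster than the phenoxide-conjugated ketones react or the far poorer carbon leaving group at the methine departs, so that all C4/C4' isomers converge on one compound.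

**Compound list**
1 | phloroglucinol | Oc1cc(O)cc(O)c1 | starting material
2 | 2-methylpropanoyl chloride | CC(C)C(=O)Cl | starting material
3 | 2-methyl-1-(2,4,6-trihydroxyphenyl)propan-1-one | CC(C)C(=O)c1c(O)cc(O)cc1O | intermediate
4 | 1-[2-hydroxy-4,6-bis(methoxymethoxy)phenyl]-2-methylpropan-1-one | CC(C)C(=O)c1c(O)cc(OCOC)cc1OCOC | intermediate
5 | benzyl 2-bromo-2-methylpropanoate | CC(C)(Br)C(=O)OCc1ccccc1 | starting material
6 | benzyl 2-[3,5-bis(methoxymethoxy)-2-(2-methylpropanoyl)phenoxy]-2-methylpropanoate | CC(C)C(=O)c1c(OCOC)cc(OCOC)cc1OC(C)(C)C(=O)OCc1ccccc1 | intermediate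
7 | benzyl 2-[3,5-dihydroxy-2-(2-methylpropanoyl)phenoxy]-2-methylpropanoate | CC(C)C(=O)c1c(O)cc(O)cc1OC(C)(C)C(=O)OCc1ccccc1 | intermediate
8 | 6-methylheptanal | CC(C)CCCCC=O | starting material
9 | benzyl 2-{3,5-dihydroxy-4-[6-methyl-1-(4-methylphenyl)sulfonylheptyl]-2-(2-methylpropanoyl)phenoxy}-2-methylpropanoate, racemic at the sulfonyl carbon | CC(C)C(=O)c1c(O)c(C(CCCCC(C)C)S(=O)(=O)c2ccc(C)cc2)c(O)cc1OC(C)(C)C(=O)OCc1ccccc1 | intermediate
10 | (2R)-2-methylbutanoic acid | CC[C@@H](C)C(=O)O | starting material
11 | (2R)-2-methylbutanoyl chloride | CC[C@@H](C)C(=O)Cl | intermediate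
12 | (2R)-2-methyl-1-(2,4,6-trihydroxyphenyl)butan-1-one | CC[C@@H](C)C(=O)c1c(O)cc(O)cc1O | intermediate
13 | (2R)-1-[2-hydroxy-4,6-bis(methoxymethoxy)phenyl]-2-methylbutan-1-one | CC[C@@H](C)C(=O)c1c(O)cc(OCOC)cc1OCOC | intermediate
14 | benzyl 2-{3,5-bis(methoxymethoxy)-2-[(2R)-2-methylbutanoyl]phenoxy}-2-methylpropanoate | CC[C@@H](C)C(=O)c1c(OCOC)cc(OCOC)cc1OC(C)(C)C(=O)OCc1ccccc1 | intermediate
15 | benzyl 2-{3,5-dihydroxy-2-[(2R)-2-methylbutanoyl]phenoxy}-2-methylpropanoate | CC[C@@H](C)C(=O)c1c(O)cc(O)cc1OC(C)(C)C(=O)OCc1ccccc1 | intermediate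
16 | benzyl 2-{[5-hydroxy-4-(6-methylheptylidene)-3-oxo-6-(2-methylpropanoyl)cyclohexa-1,5-dien-1-yl]oxy}-2-methylpropanoate (ortho-quinone methide of half B) | CC(C)CCCCC=C1C(=O)C=C(OC(C)(C)C(=O)OCc2ccccc2)C(C(=O)C(C)C)=C1O | intermediate
17 | (R)-methine-bridged dimer dibenzyl ester | CC[C@@H](C)C(=O)c1c(O)c([C@H](CCCCC(C)C)c2c(O)cc(OC(C)(C)C(=O)OCc3ccccc3)c(C(=O)C(C)C)c2O)c(O)cc1OC(C)(C)C(=O)OCc1ccccc1 | intermediate
18 | (R)-dimer diacid | CC[C@@H](C)C(=O)c1c(O)c([C@H](CCCCC(C)C)c2c(O)cc(OC(C)(C)C(=O)O)c(C(=O)C(C)C)c2O)c(O)cc1OC(C)(C)C(=O)O | intermediate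
19 | (R)-dimer bis(1,3-dioxoisoindolin-2-yl) ester | CC[C@@H](C)C(=O)c1c(O)c([C@H](CCCCC(C)C)c2c(O)cc(OC(C)(C)C(=O)ON3C(=O)c4ccccc4C3=O)c(C(=O)C(C)C)c2O)c(O)cc1OC(C)(C)C(=O)ON1C(=O)c2ccccc2C1=O | intermediate
20 | phenyl vinyl sulfone | C=CS(=O)(=O)c1ccccc1 | starting material
21 | (R)-dimer bis[4-(phenylsulfonyl)chroman], mixture at C4 and C4' | CC[C@@H](C)C(=O)c1c(O)c([C@H](CCCCC(C)C)c2c(O)c3c(c(C(=O)C(C)C)c2O)OC(C)(C)CC3S(=O)(=O)c2ccccc2)c(O)c2c1OC(C)(C)CC2S(=O)(=O)c1ccccc1 | intermediate
22 | bis(ortho-quinone methide), drawn with both halves in the C4=C4a/C5=O form (the halves may react one after the other) | CC[C@@H](C)C(=O)C1=C2OC(C)(C)CC=C2C(=O)C([C@H](CCCCC(C)C)C3=C(O)C(C(=O)C(C)C)=C4OC(C)(C)CC=C4C3=O)=C1O | intermediate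
23 | CNP0287681.1, (R) at the methine and (R) in the 2-methylbutanoyl group | CC[C@@H](C)C(=O)c1c(O)c([C@H](CCCCC(C)C)c2c(O)c3c(c(C(=O)C(C)C)c2O)OC(C)(C)CC3)c(O)c2c1OC(C)(C)CC2 | target

**Step count**
Total: 14 steps. Longest linear sequence: 10 steps (steps 1 to 5 and 10 to 14, from phloroglucinol).

**Steps most likely to fail**

*Step 10.* Four processes may spoil it:
- poor facial selectivity on the flexible, alkyl-substituted quinone methide;
- a fast uncatalysed addition of the phenoxide;
- tautomerisation of the quinone methide to the alkenylphenol;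
- erosion of the configuration by reversible C–C cleavage under base.

The fallback replaces asymmetric catalysis by separation. It sets out from 9 and 15 and comes back at 17. The coupling is run without the chiral catalyst (NaHCO3, CHCl3/H2O, 0 °C) to give the methine-epimeric dibenzyl ester mixture F1. Its two components are diastereomers thanks to the (R)-2-methylbutanoyl group, and they are separated by preparative chromatography on an amylose-based chiral stationary phase. The (R) epimer is 17.

*Step 13.* Three processes may spoil it: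
- one of the two annulations may stall;
- hydrogen transfer from a phenol to the α-sulfonyl radical may end the sequence before ring closure;
- the tertiary radical may be oxidised to the oxocarbenium ion before it meets the olefin.

The fallback inverts the order of events, so that each annulation is a single event on a simple monomer and the coupling comes last. It sets out from 7 and 15 and comes back at 23.
- Half B: 7 is hydrogenolysed (H2, Pd/C) to 2-[3,5-dihydroxy-2-(2-methylpropanoyl)phenoxy]-2-methylpropanoic acid F2 and esterified (N-hydroxyphthalimide, DIC) to its 1,3-dioxoisoindolin-2-yl ester F3. Annulation with 20 (fac-Ir(ppy)3, 450 nm) gives 1-[5,7-dihydroxy-2,2-dimethyl-4-(phenylsulfonyl)chroman-8-yl]-2-methylpropan-1-one F4. Desulfonylation (NaBH4) gives 1-(5,7-dihydroxy-2,2-dimethylchroman-8-yl)-2-methylpropan-1-one F5, which is converted with 8 and 4-methylbenzenesulfinic acid into the C6 sulfonylalkyl chroman F6.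
- Half A: 15 is taken in the same way through 2-{3,5-dihydroxy-2-[(2R)-2-methylbutanoyl]phenoxy}-2-methylpropanoic acid F7, its 1,3-dioxoisoindolin-2-yl ester F8 and the 4-(phenylsulfonyl)chroman ketone F9 to (2R)-1-(5,7-dihydroxy-2,2-dimethylchroman-8-yl)-2-methylbutan-1-one F10.
- Coupling: F6 and F10 are joined under the conditions of step 10 through the chroman ortho-quinone methide F11. Each chroman has only C6 free, so the coupling has no regiochemical choice and should give 23 directly.

*Step 14.* Three processes may spoil it:
- the quinone methide may tautomerise to the chromene, which borohydride does not reduce;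
- hydride may attack a ketone;
- base may cleave the dimer at the methine, with hydride trapping the fragment.

The fallback separates elimination from reduction. It sets out from 21 and comes back at 23. Sulfinate is eliminated on purpose with the weak base 2,6-lutidine in warm MeCN, through 22 and its tautomerisation, to the bis(2,2-dimethyl-2H-chromene) dimer F12. Both C3=C4 bonds are then saturated under neutral conditions (H2, Pd/C, EtOAc, 20 °C).

**Further compounds**
F1 | step 10 | methine-epimeric dibenzyl ester mixture | CC[C@@H](C)C(=O)c1c(O)c(C(CCCCC(C)C)c2c(O)cc(OC(C)(C)C(=O)OCc3ccccc3)c(C(=O)C(C)C)c2O)c(O)cc1OC(C)(C)C(=O)OCc1ccccc1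
F2 | step 13 | 2-[3,5-dihydroxy-2-(2-methylpropanoyl)phenoxy]-2-methylpropanoic acid | CC(C)C(=O)c1c(O)cc(O)cc1OC(C)(C)C(=O)O
F3 | step 13 | 1,3-dioxoisoindolin-2-yl ester of F2 | CC(C)C(=O)c1c(O)cc(O)cc1OC(C)(C)C(=O)ON1C(=O)c2ccccc2C1=O
F4 | step 13 | 1-[5,7-dihydroxy-2,2-dimethyl-4-(phenylsulfonyl)chroman-8-yl]-2-methylpropan-1-one | CC(C)C(=O)c1c(O)cc(O)c2c1OC(C)(C)CC2S(=O)(=O)c1ccccc1
F5 | step 13 | 1-(5,7-dihydroxy-2,2-dimethylchroman-8-yl)-2-methylpropan-1-one | CC(C)C(=O)c1c(O)cc(O)c2c1OC(C)(C)CC2
F6 | step 13 | 1-{5,7-dihydroxy-2,2-dimethyl-6-[6-methyl-1-(4-methylphenyl)sulfonylheptyl]chroman-8-yl}-2-methylpropan-1-one | CC(C)C(=O)c1c(O)c(C(CCCCC(C)C)S(=O)(=O)c2ccc(C)cc2)c(O)c2c1OC(C)(C)CC2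
F7 | step 13 | 2-{3,5-dihydroxy-2-[(2R)-2-methylbutanoyl]phenoxy}-2-methylpropanoic acid | CC[C@@H](C)C(=O)c1c(O)cc(O)cc1OC(C)(C)C(=O)O
F8 | step 13 | 1,3-dioxoisoindolin-2-yl ester of F7 | CC[C@@H](C)C(=O)c1c(O)cc(O)cc1OC(C)(C)C(=O)ON1C(=O)c2ccccc2C1=O
F9 | step 13 | (2R)-1-[5,7-dihydroxy-2,2-dimethyl-4-(phenylsulfonyl)chroman-8-yl]-2-methylbutan-1-one | CC[C@@H](C)C(=O)c1c(O)cc(O)c2c1OC(C)(C)CC2S(=O)(=O)c1ccccc1
F10 | step 13 | (2R)-1-(5,7-dihydroxy-2,2-dimethylchroman-8-yl)-2-methylbutan-1-one | CC[C@@H](C)C(=O)c1c(O)cc(O)c2c1OC(C)(C)CC2
F11 | step 13 | chroman ortho-quinone methide from F6 | CC(C)CCCCC=C1C(=O)C2=C(OC(C)(C)CC2)C(C(=O)C(C)C)=C1O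
F12 | step 14 | bis(2,2-dimethyl-2H-chromene) dimer | CC[C@@H](C)C(=O)c1c(O)c([C@H](CCCCC(C)C)c2c(O)c3c(c(C(=O)C(C)C)c2O)OC(C)(C)C=C3)c(O)c2c1OC(C)(C)C=C2
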